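The bond broken in the retrosynthesis is C3–C4 of the cyclohexanone ring (C1 quaternary carbinol carrying C7H2OBz, C2 ketone, C3 methylene, C4–C6 carbinols). The β-hydroxy ketone C2(=O)–C3H2–C4H(OH) is read as the aldol of a sugar-derived keto aldehyde. One Ferrier carbocyclisation of a 4-C-branched 6-deoxyhex-5-enopyranose therefore unmasks the C2 ketone, forms C3–C4, closes the carbocycle and sets the C4 carbinol. The precursor is a pyranosyl acetate with an exocyclic C5=C6 enol ether, a quaternary C4 carrying the benzoyloxymethyl branch, a 2-benzoate and a cis-3,4-acetonide. It is built from diacetone-D-mannose, whose formaldehyde aldol creates the quaternary carbon inside the acetonide.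

Key step: step 9

Remark: centres that are erased later (the anomeric carbon and sugar C5) are carried as mixtures and left undefined in the SMILES; the anomeric group of the key-step precursor is a spectator and is chosen as acetate so that the lactol can be capped without acid.

Numbering: mannose C1/C2/C3/C4/C5 become sugar C5/C4/C3/C2/C1 of the pyranose and ring C2/C1/C6/C5/C4 of the target; the Wittig carbon becomes sugar C6 (ring C3), the formaldehyde carbon becomes C7, and mannose C6 is lost.

Step 1
Reactants: 1 2,3:5,6-di-O-isopropylidene-α-D-mannofuranose; 2 formaldehyde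
Product: 3 2-C-(hydroxymethyl)-2,3:5,6-di-O-isopropylidene-D-mannofuranose
Conditions: 37% aq. HCHO (excess), K2CO3, MeOH, 65 °C
Reagents that add atoms: formaldehyde, C=O
Why: Base-mediated crossed aldol addition: the ring-opened aldehyde enolises at C2 and adds formaldehyde, and because only the epimer with O2 cis to O3 can re-close to the cis-fused furanose lactol, the reversible aldol should drain to the manno-configured quaternary centre (future ring C1 with C7).

Step 2
Reactants: 3 2-C-(hydroxymethyl)-2,3:5,6-di-O-isopropylidene-D-mannofuranose; 4 methyltriphenylphosphonium bromide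
Product: 5 1,2-dideoxy-3-C-(hydroxymethyl)-3,4:6,7-di-O-isopropylidene-D-manno-hept-1-enitol
Conditions: Ph3PCH3Br (4 equiv), n-BuLi (3.9 equiv), THF, −20 °C → rt
Reagents that add atoms: methyltriphenylphosphonium bromide, [Br-].C[P+](c1ccccc1)(c1ccccc1)c1ccccc1
Why: Wittig methylenation of the aldehyde tautomer of the lactol, with excess ylide also deprotonating the two hydroxyls; the quaternary α-carbon cannot epimerise and no stereocentre is formed.

Step 3
Reactants: 5 1,2-dideoxy-3-C-(hydroxymethyl)-3,4:6,7-di-O-isopropylidene-D-manno-hept-1-enitol; 6 benzoyl chloride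
Product: 7 5-O-benzoyl-3-C-(benzoyloxymethyl)-1,2-dideoxy-3,4:6,7-di-O-isopropylidene-D-manno-hept-1-enitol
Conditions: BzCl (2.5 equiv), DMAP (cat.), pyridine, 0 °C → rt
Reagents that add atoms: benzoyl chloride, O=C(Cl)c1ccccc1
Why: DMAP-catalysed acylation of the only two free hydroxyls (the primary branch alcohol and the secondary alcohol released from the lactol) places both benzoates of the target at once without touching a stereocentre.

Step 4
Reactants: 7 5-O-benzoyl-3-C-(benzoyloxymethyl)-1,2-dideoxy-3,4:6,7-di-O-isopropylidene-D-manno-hept-1-enitol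
Product: 8 5-O-benzoyl-3-C-(benzoyloxymethyl)-3,4:6,7-di-O-isopropylidene-D/L-glycero-D-manno-heptitol (C2 epimers)
Conditions: OsO4 (2 mol%), NMO (1.5 equiv), acetone–H2O (4:1), rt
Reagents that add atoms: osmium tetroxide (catalytic oxygen carrier), O=[Os](=O)(=O)=O; N-methylmorpholine N-oxide, C[N+]1([O-])CCOCC1; water, O
Why: Upjohn dihydroxylation of the monosubstituted alkene, the only oxidisable π-bond; the new carbinol forms as an epimer mixture, which is harmless because this carbon becomes sp2 in step 8.

Step 5
Reactants: 8 5-O-benzoyl-3-C-(benzoyloxymethyl)-3,4:6,7-di-O-isopropylidene-D/L-glycero-D-manno-heptitol (C2 epimers)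
Product: 9 5-O-benzoyl-3-C-(benzoyloxymethyl)-1-deoxy-1-iodo-3,4:6,7-di-O-isopropylidene-D/L-glycero-D-manno-heptitol
Conditions: PPh3 (1.3 equiv), I2 (1.3 equiv), imidazole (2.6 equiv), THF, 0 °C → rt
Reagents that add atoms: iodine, II
Why: Garegg–Samuelsson (Appel-type) iodination through an alkoxyphosphonium salt and SN2 attack of iodide, selective for the primary hydroxyl because the secondary one is flanked by the quaternary carbon; esters and acetonides are inert.

Step 6
Reactants: 9 5-O-benzoyl-3-C-(benzoyloxymethyl)-1-deoxy-1-iodo-3,4:6,7-di-O-isopropylidene-D/L-glycero-D-manno-heptitol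
Product: 12 2-O-benzoyl-4-C-(benzoyloxymethyl)-6-deoxy-6-iodo-3,4-O-isopropylidene-hexopyranose (D-altro/L-galacto C5 epimers), via triol 10 (not isolated), via hydroxy aldehyde 11 (not isolated)
Conditions: H5IO6 (1.3 equiv), EtOAc, rt
Reagents that add atoms: none
Why: Periodic acid should hydrolyse the monosubstituted terminal dioxolane much faster than the fully substituted internal one and cleave the freed glycol (Malaprade reaction), after which the δ-hydroxy aldehyde closes to the pyranose hemiacetal; the iodohydrin is not a glycol and is not cleaved.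

Step 7
Reactants: 12 2-O-benzoyl-4-C-(benzoyloxymethyl)-6-deoxy-6-iodo-3,4-O-isopropylidene-hexopyranose (D-altro/L-galacto C5 epimers); 13 acetic anhydride
Product: 14 1-O-acetyl-2-O-benzoyl-4-C-(benzoyloxymethyl)-6-deoxy-6-iodo-3,4-O-isopropylidene-hexopyranose (D-altro/L-galacto C5 epimers)
Conditions: Ac2O, DMAP (cat.), pyridine, 0 °C → rt
Reagents that add atoms: acetic anhydride, CC(=O)OC(C)=O
Why: DMAP-catalysed acetylation of the hemiacetal hydroxyl, the only free hydroxyl of the pyranose form, fixes the ring under non-acidic conditions and installs the anomeric leaving group for step 9.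

Step 8
Reactants: 14 1-O-acetyl-2-O-benzoyl-4-C-(benzoyloxymethyl)-6-deoxy-6-iodo-3,4-O-isopropylidene-hexopyranose (D-altro/L-galacto C5 epimers)
Product: 15 1-O-acetyl-2-O-benzoyl-4-C-(benzoyloxymethyl)-6-deoxy-3,4-O-isopropylidene-D-arabino-hex-5-enopyranose
Conditions: AgF (3 equiv), pyridine, rt, dark
Reagents that add atoms: none
Why: Silver-assisted E2 dehydroiodination of a 6-deoxy-6-iodopyranose, the standard entry to hex-5-enopyranose enol ethers; H5 is the only β-hydrogen because C4 is quaternary, both C5 epimers converge, and esters and acetonide tolerate AgF in pyridine.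

Step 9
Reactants: 15 1-O-acetyl-2-O-benzoyl-4-C-(benzoyloxymethyl)-6-deoxy-3,4-O-isopropylidene-D-arabino-hex-5-enopyranose
Product: 17 1,6-O-isopropylidene acetal of the target, via mercurio keto aldehyde 16 (not isolated)
Conditions: Hg(OCOCF3)2 (5 mol%), acetone–H2O (2:1), rt
Reagents that add atoms: water, O
Why: Mercury(II) and water add across the electron-rich C5=C6 enol ether to give a C5 hemiketal that collapses, opening the pyranose to the C5 ketone carrying CH2HgX and, after loss of acetic acid from the C1 hemiacetal acetate, the C1 aldehyde (16), whose α-mercurio ketone then adds as a mercury enolate to the aldehyde. The closest known reaction type is the Ferrier carbocyclisation of 6-deoxyhex-5-enopyranosides and the corresponding pyranosyl esters with catalytic mercury(II). The one ring is closed by a 6-(enolendo)-exo-trig aldol that forms ring bond C3–C4 (sugar C6–C1). The new carbinol C4 is set in a chair-like transition state that places the hydroxyl trans to the sugar O3 substituent, here held on the lower face by the cis-fused dioxolane, so it should come out cis to the C5 benzoate and 1,3-trans to O6 as the target requires. The step needs enolisation toward C3 only and survival of the β-hydroxy ketone and esters: the quaternary C1 (sugar C4) forbids enolisation and β-elimination on its side, and near-neutral aqueous acetone spares benzoates and acetonide.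

Step 10
Reactants: 17 1,6-O-isopropylidene acetal of the target
Product: 18 [(1S,2S,3R,4R)-3-(benzoyloxy)-1,2,4-trihydroxy-6-oxocyclohexyl]methyl benzoate
Conditions: TFA–H2O (9:1), 0 °C
Reagents that add atoms: none
Why: Acid-catalysed hydrolysis of the isopropylidene acetal (oxocarbenium ion trapped by water) frees the C1 and C6 hydroxyls; cold, short exposure should leave the benzoates in place and the β-hydroxy ketone undehydrated, and no stereocentre is involved.

Compound list
1 | 2,3:5,6-di-O-isopropylidene-α-D-mannofuranose (commercial; one step from D-mannose) | O[C@H]1O[C@H]([C@H]2COC(C)(C)O2)[C@@H]2OC(C)(C)O[C@H]12 | starting material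
2 | formaldehyde (37% aqueous) | C=O | starting material
3 | 2-C-(hydroxymethyl)-2,3:5,6-di-O-isopropylidene-D-mannofuranose (anomers) | OC1O[C@H]([C@H]2COC(C)(C)O2)[C@@H]2OC(C)(C)O[C@]12CO | intermediate
4 | methyltriphenylphosphonium bromide | [Br-].C[P+](c1ccccc1)(c1ccccc1)c1ccccc1 | starting material
5 | 1,2-dideoxy-3-C-(hydroxymethyl)-3,4:6,7-di-O-isopropylidene-D-manno-hept-1-enitol | C=C[C@@]1(CO)OC(C)(C)O[C@H]1[C@H](O)[C@H]1COC(C)(C)O1 | intermediate
6 | benzoyl chloride | O=C(Cl)c1ccccc1 | starting material
7 | 5-O-benzoyl-3-C-(benzoyloxymethyl)-1,2-dideoxy-3,4:6,7-di-O-isopropylidene-D-manno-hept-1-enitol | C=C[C@@]1(COC(=O)c2ccccc2)OC(C)(C)O[C@H]1[C@H](OC(=O)c1ccccc1)[C@H]1COC(C)(C)O1 | intermediate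
8 | 5-O-benzoyl-3-C-(benzoyloxymethyl)-3,4:6,7-di-O-isopropylidene-D/L-glycero-D-manno-heptitol (C2 epimers) | OCC(O)[C@@]1(COC(=O)c2ccccc2)OC(C)(C)O[C@H]1[C@H](OC(=O)c1ccccc1)[C@H]1COC(C)(C)O1 | intermediate
9 | 5-O-benzoyl-3-C-(benzoyloxymethyl)-1-deoxy-1-iodo-3,4:6,7-di-O-isopropylidene-D/L-glycero-D-manno-heptitol | ICC(O)[C@@]1(COC(=O)c2ccccc2)OC(C)(C)O[C@H]1[C@H](OC(=O)c1ccccc1)[C@H]1COC(C)(C)O1 | intermediate
10 | triol from 9 after loss of the terminal acetonide (6,7-diol; not isolated) | ICC(O)[C@@]1(COC(=O)c2ccccc2)OC(C)(C)O[C@H]1[C@H](OC(=O)c1ccccc1)[C@H](O)CO | intermediate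
11 | open-chain hydroxy aldehyde: 2-O-benzoyl-4-C-(benzoyloxymethyl)-6-deoxy-6-iodo-3,4-O-isopropylidene-aldehydo-hexose (not isolated) | ICC(O)[C@@]1(COC(=O)c2ccccc2)OC(C)(C)O[C@H]1[C@H](OC(=O)c1ccccc1)C=O | intermediate
12 | 2-O-benzoyl-4-C-(benzoyloxymethyl)-6-deoxy-6-iodo-3,4-O-isopropylidene-hexopyranose (D-altro/L-galacto C5 epimers, anomers) | O=C(OC[C@@]1(OC(C)(C)O2)C(CI)OC(O)[C@@H](OC(=O)c3ccccc3)[C@@H]12)c1ccccc1 | intermediate
13 | acetic anhydride | CC(=O)OC(C)=O | starting material
14 | 1-O-acetyl-2-O-benzoyl-4-C-(benzoyloxymethyl)-6-deoxy-6-iodo-3,4-O-isopropylidene-hexopyranose (D-altro/L-galacto C5 epimers, anomers) | O=C(OC[C@@]1(OC(C)(C)O2)C(CI)OC(OC(C)=O)[C@@H](OC(=O)c3ccccc3)[C@@H]12)c1ccccc1 | intermediate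
15 | 1-O-acetyl-2-O-benzoyl-4-C-(benzoyloxymethyl)-6-deoxy-3,4-O-isopropylidene-D-arabino-hex-5-enopyranose (anomers) | O=C(OC[C@@]1(OC(C)(C)O2)C(=C)OC(OC(C)=O)[C@@H](OC(=O)c3ccccc3)[C@@H]12)c1ccccc1 | intermediate
16 | acyclic 6-(trifluoroacetoxymercurio) 5-keto aldehyde: 2-O-benzoyl-4-C-(benzoyloxymethyl)-6-deoxy-3,4-O-isopropylidene-6-mercurio-D-arabino-hexos-5-ulose (not isolated) | O=C[C@@H](OC(=O)c1ccccc1)[C@@H]1OC(C)(C)O[C@]1(COC(=O)c1ccccc1)C(=O)C[Hg]OC(=O)C(F)(F)F | intermediate
17 | 1,6-O-isopropylidene acetal of the target (cis-fused dioxolane on ring C1/C6; C4 hydroxyl free, cis to the C5 benzoate) | O=C(OC[C@@]1(OC(C)(C)O2)C(=O)C[C@@H](O)[C@@H](OC(=O)c3ccccc3)[C@@H]12)c1ccccc1 | intermediate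
18 | [(1S,2S,3R,4R)-3-(benzoyloxy)-1,2,4-trihydroxy-6-oxocyclohexyl]methyl benzoate | O=C(OC[C@@]1(O)C(=O)C[C@@H](O)[C@@H](OC(=O)c2ccccc2)[C@@H]1O)c1ccccc1 | target

Total step count: 10. Longest linear sequence: 10 steps (1 to 18).

Steps most likely to fail

1. Step 9. The aldol closure may show poor facial selectivity at the new carbinol because the fused dioxolane distorts the chair-like transition state, or the β-hydroxy ketone may lose water under the metal-mediated conditions. The fallback sets out from 15 and separates hydration from ring closure without metal. Brief treatment with dilute aqueous acid in THF should hydrolyse the enol ether and expel the anomeric acetate to give the keto aldehyde 2-O-benzoyl-4-C-(benzoyloxymethyl)-6-deoxy-3,4-O-isopropylidene-D-arabino-hexos-5-ulose F1. This is then cyclised by enamine catalysis with proline (either enantiomer, DMSO, rt) in the same 6-(enolendo)-exo-trig aldol, so that the catalyst and not the substrate sets the facial sense. The fallback comes back to the route at 17.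

2. Step 2. The alkoxide of the β-hydroxy aldehyde may lose formaldehyde by retro-aldol cleavage under the basic ylide conditions, or methylenation of the hindered aldehyde may be slow. The fallback sets out from 3. Selective silylation of the primary hydroxyl (TBSCl, imidazole, DMF, 0 °C) should give 2-C-(tert-butyldimethylsilyloxymethyl)-2,3:5,6-di-O-isopropylidene-D-mannofuranose F2, which has no alkoxide β to the aldehyde. Wittig methylenation as in step 2 then gives 3-C-(tert-butyldimethylsilyloxymethyl)-1,2-dideoxy-3,4:6,7-di-O-isopropylidene-D-manno-hept-1-enitol F3, and TBAF in THF removes the silyl group. The fallback comes back to the route at 5.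

3. Step 10. Acid may dehydrate the β-hydroxy ketone or cause acyl migration before the hindered acetal is fully hydrolysed. The fallback sets out from 14 and removes the acetal before the carbocycle exists. Aqueous TFA at 0 °C should give the diol 1-O-acetyl-2-O-benzoyl-4-C-(benzoyloxymethyl)-6-deoxy-6-iodo-hexopyranose F4. AgF in pyridine then gives 1-O-acetyl-2-O-benzoyl-4-C-(benzoyloxymethyl)-6-deoxy-D-arabino-hex-5-enopyranose F5. The mercury(II)-catalysed carbocyclisation of step 9, which tolerates free hydroxyls, is then run on F5. The fallback comes back to the route at 18 with no final deprotection.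

Further compounds
F1 | step 9 | 2-O-benzoyl-4-C-(benzoyloxymethyl)-6-deoxy-3,4-O-isopropylidene-D-arabino-hexos-5-ulose | O=C[C@@H](OC(=O)c1ccccc1)[C@@H]1OC(C)(C)O[C@]1(COC(=O)c1ccccc1)C(C)=O
F2 | step 2 | 2-C-(tert-butyldimethylsilyloxymethyl)-2,3:5,6-di-O-isopropylidene-D-mannofuranose | OC1O[C@H]([C@H]2COC(C)(C)O2)[C@@H]2OC(C)(C)O[C@]12CO[Si](C)(C)C(C)(C)C
F3 | step 2 | 3-C-(tert-butyldimethylsilyloxymethyl)-1,2-dideoxy-3,4:6,7-di-O-isopropylidene-D-manno-hept-1-enitol | C=C[C@@]1(CO[Si](C)(C)C(C)(C)C)OC(C)(C)O[C@H]1[C@H](O)[C@H]1COC(C)(C)O1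
F4 | step 10 | 1-O-acetyl-2-O-benzoyl-4-C-(benzoyloxymethyl)-6-deoxy-6-iodo-hexopyranose (D-altro/L-galacto C5 epimers) | O=C(OC[C@@]1(O)C(CI)OC(OC(C)=O)[C@@H](OC(=O)c2ccccc2)[C@@H]1O)c1ccccc1
F5 | step 10 | 1-O-acetyl-2-O-benzoyl-4-C-(benzoyloxymethyl)-6-deoxy-D-arabino-hex-5-enopyranose | O=C(OC[C@@]1(O)C(=C)OC(OC(C)=O)[C@@H](OC(=O)c2ccccc2)[C@@H]1O)c1ccccc1
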